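**Assumption:** Giganteone A has no stereocentre, and its biaryl axis carries only two ortho substituents and rotates freely, so the compound is achiral and no stereocontrol is needed.

## Retrosynthetic overview

1. Giganteone A ⇒ two molecules of malabaricone C, cut at the biaryl bond between catechol C6 and acylresorcinol C3. Both carbons are natively nucleophilic; in the forward sense one catechol is oxidised to its ortho-quinone (an aryl-cation, vinylogous enolonium equivalent) and the acylresorcinol of the second molecule attacks it.
2. Malabaricone C ⇒ its tetramethyl ether (global O-demethylation).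
3. Tetramethyl ether ⇒ 8-(3,4-dimethoxyphenyl)octyl Grignard reagent + 2,6-dimethoxybenzoyl chloride.
4. 8-Aryloctyl bromide ⇒ 3,4-dimethoxyphenyl Grignard reagent + 1,8-dibromooctane.
5. Rings: none is formed; all benzene rings are bought, and the two monomer halves are joined in the last step.

## Route

**Step 1**
Reactants: 1 4-bromo-1,2-dimethoxybenzene; 2 1,8-dibromooctane (3 equiv)
Product: 4 4-(8-bromooctyl)-1,2-dimethoxybenzene, via 3,4-dimethoxyphenylmagnesium bromide 3 (not isolated)
Conditions: Mg turnings, I2 (cat.), THF, 50 °C; then add to 2, Li2CuCl4 (3 mol%), THF, 0 °C to rt; excess 2 recovered by vacuum distillation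
Reagents that add atoms: none
Why: Kochi-type Li2CuCl4-catalysed coupling of an aryl Grignard reagent with a primary alkyl bromide, held at mono-substitution by the threefold excess of dibromide; no stereocentre is formed.

**Step 2**
Reactants: 4 4-(8-bromooctyl)-1,2-dimethoxybenzene; 5 2,6-dimethoxybenzoyl chloride
Product: 7 1-(2,6-dimethoxyphenyl)-9-(3,4-dimethoxyphenyl)nonan-1-one, via 8-(3,4-dimethoxyphenyl)octylmagnesium bromide 6 (not isolated)
Conditions: Mg turnings, THF, 50 °C; then add to 5, Fe(acac)3 (3 mol%), THF, −78 °C, 20 min
Reagents that add atoms: none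
Why: Iron-catalysed acylation of an alkyl Grignard reagent with an acid chloride outruns carbonyl addition at −78 °C, and the di-ortho-methoxy aryl ketone formed is too hindered to take up a second equivalent; no stereocentre is formed.

**Step 3**
Reactants: 7 1-(2,6-dimethoxyphenyl)-9-(3,4-dimethoxyphenyl)nonan-1-one
Product: 8 malabaricone C, 1-(2,6-dihydroxyphenyl)-9-(3,4-dihydroxyphenyl)nonan-1-one
Conditions: BBr3 (6 equiv), CH2Cl2, −78 °C to rt, 12 h; then H2O, 0 °C
Reagents that add atoms: none
Why: BBr3 demethylation of aryl methyl ethers (Lewis-acid complexation, then bromide attack on the methyl group) frees all four phenols while the ketone and the saturated chain are inert; no stereocentre is involved.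

**Step 4**
Reactants: 8 malabaricone C (two molecules: one is oxidised, the other is the nucleophile)
Product: 10 giganteone A, via malabaricone C ortho-quinone 9 (not isolated)
Conditions: NaIO4 (0.35 equiv, added over 1 h), MeCN/aq. NaH2PO4–Na2HPO4 buffer pH 7.4 (1:1), 0.2 M in 8, 0 °C, under argon; acidify to pH 3, EtOAc extraction; unreacted 8 recovered
Reagents that add atoms: none
Why: Proposed new method: periodate oxidises only the catechol of part of 8 to ortho-quinone 9, in which the natively nucleophilic C6 has become a Michael-acceptor carbon (aryl-cation, vinylogous enolonium equivalent); the more acidic, partly ionised acylresorcinol of a second molecule of 8 attacks through its C3 (ortho and para to its two OH groups) at the unsubstituted β-carbon C6 next to the chain, and tautomerisation of both rings restores aromaticity; the closest known reaction type is the biomimetic coupling of catechol ortho-quinones with phloroglucinol- or resorcinol-type C-nucleophiles (dehydrodicatechin-type biaryl formation) and the Michael arylation of ortho-quinones by 1,3-dicarbonyl compounds; no stereocentre is formed.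

## Compound list

1 | 4-bromo-1,2-dimethoxybenzene | COc1ccc(Br)cc1OC | starting material
2 | 1,8-dibromooctane | BrCCCCCCCCBr | starting material
3 | 3,4-dimethoxyphenylmagnesium bromide (not isolated) | COc1ccc([Mg]Br)cc1OC | intermediate
4 | 4-(8-bromooctyl)-1,2-dimethoxybenzene | COc1ccc(CCCCCCCCBr)cc1OC | intermediate
5 | 2,6-dimethoxybenzoyl chloride | COc1cccc(OC)c1C(=O)Cl | starting material
6 | 8-(3,4-dimethoxyphenyl)octylmagnesium bromide (not isolated) | COc1ccc(CCCCCCCC[Mg]Br)cc1OC | intermediate
7 | 1-(2,6-dimethoxyphenyl)-9-(3,4-dimethoxyphenyl)nonan-1-one | COc1ccc(CCCCCCCCC(=O)c2c(OC)cccc2OC)cc1OC | intermediate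
8 | malabaricone C, 1-(2,6-dihydroxyphenyl)-9-(3,4-dihydroxyphenyl)nonan-1-one | O=C(CCCCCCCCc1ccc(O)c(O)c1)c1c(O)cccc1O | intermediate
9 | malabaricone C ortho-quinone, 4-[9-(2,6-dihydroxyphenyl)-9-oxononyl]cyclohexa-3,5-diene-1,2-dione (not isolated) | O=C(CCCCCCCCC1=CC(=O)C(=O)C=C1)c1c(O)cccc1O | intermediate
10 | giganteone A, 1-[3-{2-[9-(2,6-dihydroxyphenyl)-9-oxononyl]-4,5-dihydroxyphenyl}-2,6-dihydroxyphenyl]-9-(3,4-dihydroxyphenyl)nonan-1-one (achiral) | O=C(CCCCCCCCc1cc(O)c(O)cc1-c1ccc(O)c(C(=O)CCCCCCCCc2ccc(O)c(O)c2)c1O)c1c(O)cccc1O | target

## Step count and risks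

Total step count: 4. Longest linear sequence: 4 steps (1 → 4 → 7 → 8 → 10).

**Step 4 (most likely to fail).** The catechol ring of a second monomer can compete with the acylresorcinol as the nucleophile. The product's biaryl catechol can also be re-oxidised by redox exchange and close to a dibenzofuran. Sub-stoichiometric, slowly added oxidant and recycling of 8 limit both, and a dithionite wash in the work-up would return any residual quinone to catechol.
Fallback, setting out from 8 and coming back at 10: separate the two roles. Part of 8 is heated with 2,2-dimethoxypropane and catalytic TsOH in benzene to give malabaricone C catechol acetonide F1, which cannot be oxidised and can act only through its acylresorcinol ring. A second portion of 8 is oxidised fully to 9 (NaIO4, 1.0 equiv, aqueous MeCN, 0 °C) and added slowly to F1 (3 equiv) in the same buffered medium to give giganteone A mono-acetonide F2. TFA/H2O (9:1, rt) removes the acetonide and gives 10.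

**Step 2.** The hindered aroyl chloride may react sluggishly, or the alkyl Grignard reagent may homocouple under iron catalysis.
Fallback, setting out from 4 (through its Grignard reagent 6) and coming back at 7: add 6 to commercial 2,6-dimethoxybenzaldehyde (THF, 0 °C, water quench) to give racemic 1-(2,6-dimethoxyphenyl)-9-(3,4-dimethoxyphenyl)nonan-1-ol F3. Oxidise this benzylic alcohol with IBX (EtOAc, 75 °C) to ketone 7.

**Step 1.** The statistical mono-coupling can give the 1,8-diaryloctane and biaryl homocoupling products, and separation from excess 2 costs yield.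
Fallback, setting out from 1 and coming back at 4: hydroborate commercial 8-bromo-1-octene with 9-borabicyclo[3.3.1]nonane (THF, rt) to give B-(8-bromooctyl)-9-borabicyclo[3.3.1]nonane F4, used without isolation. Couple it with 1 in a B-alkyl Suzuki–Miyaura reaction (Pd(dppf)Cl2 3 mol%, K3PO4, THF/H2O, 60 °C); the zerovalent palladium inserts into the aryl bromide much faster than into the primary alkyl bromide, giving 4 directly.

## Further compounds

F1 | step 4 | malabaricone C catechol acetonide, 1-(2,6-dihydroxyphenyl)-9-(2,2-dimethyl-1,3-benzodioxol-5-yl)nonan-1-one | O=C(CCCCCCCCc1ccc2OC(C)(C)Oc2c1)c1c(O)cccc1O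
F2 | step 4 | giganteone A mono-acetonide (acetonide on the catechol at the chain end of the acylresorcinol unit) | O=C(CCCCCCCCc1cc(O)c(O)cc1-c1ccc(O)c(C(=O)CCCCCCCCc2ccc3OC(C)(C)Oc3c2)c1O)c1c(O)cccc1O
F3 | step 2 | 1-(2,6-dimethoxyphenyl)-9-(3,4-dimethoxyphenyl)nonan-1-ol (racemic) | COc1ccc(CCCCCCCCC(O)c2c(OC)cccc2OC)cc1OC
F4 | step 1 | B-(8-bromooctyl)-9-borabicyclo[3.3.1]nonane | BrCCCCCCCCB1C2CCCC1CCC2
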